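The ratio I started from was the enzyme charge of elm over that of oak, 2.31, with substrate and added ligand charged alike.

the same everywhere: substrate 0.20 M; added ligand 69 µM

| flask | enzyme | remark |
|---|---|---|
| oak | 13 µM | run made earlier |
| elm | 30 µM | run made earlier |
| flask | 20 µM |  |

- oak (time / min: target / %, substrate / %): 0.833: 16.8, 83.6; 2.50: 41.3, 57.6; 4.00: 57.6, 43.3; 6.00: 70.7, 29.6; 10.0: 83.4, 15.8; 12.0: 87.2, 12.8
- elm (time / min: target / %, substrate / %): 2.00: 62.2, 37.7; 4.00: 82.2, 18.1; 6.00: 89.6, 10.2; 8.00: 92.8, 7.2; 10.0: 94.3, 5.5; 12.0: 95.5, 4.3

(each reading ± 0.3 percentage points)

- factor on the rate of making target when 30% of the substrate are converted if enzyme is charged twice over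
- factor on the rate when 30% of the substrate are converted if enzyme is charged at 200 µM instead



If the rate follows the enzyme charge, oak should need that factor more time than elm to reach the same fraction of substrate left. I tested this at two places in the runs, one early and one late, and the two answers are not wholly separate, since oak's reading of 29.6% at 6.00 min enters both. Elm had 37.7% left at 2.00 min, and oak, interpolated on the logarithm between its neighbouring readings, got there at 4.73 min, a factor of 2.36. Elm had 18.1% left at 4.00 min, and oak got there at 9.13 min, a factor of 2.28.

The logarithm of such a factor over the logarithm of the charge ratio gives the power of the enzyme charge by which the time to equal conversion shrinks. The early place gave 1.03 and the late place 0.987. I took their mean, 1.01, as my enzyme order, the reaction order in enzyme.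

For the flask with 0.0400 mM of enzyme, my reckoning gave a factor of 2.01. For 200 µM it gave 10.2, but with a caveat. In oak and elm, added ligand stood above enzyme, whereas at 200 µM its charge is 0.345 of the enzyme charge, so this number was an extrapolation.

The forecast gave 2 (1.8 to 2.1) for doubling and 3.5 (3 to 10) for 200 µM. Its ground was that if added ligand were a required partner, “active enzyme caps near” the ligand charge, and it called this a judgement. On the second number it differed from mine.

The simulation gave 2.03 for doubling and 11.3 at 200 µM.

    2 enzyme → spent catalyst (k = 140 /M/s)
    enzyme + added ligand ⇌ idle complex (K = 7500 /M, k = 2200 /M/s)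
    substrate + enzyme → target + enzyme, rate k3*[substrate]^1.5*[enzyme]/(1 + ([substrate]/Kh3)^1.5) (0.110 M, k = 3100 /M^1.5/s)

In the flask at 1.20 min, enzyme stood at 56.7% of its charge, idle complex at 27.2% and spent catalyst at 16.0%, with added ligand at 92.1% of its own charge. Read as an enzyme order, doubling the flask's charge gave 1.02, and the step to 200 µM gave 1.05, against 1.01 from oak and elm.

The readings come from a simulation for substances that don't exist; noise was put on by code.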